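**Retrosynthetic overview**
1. The strategy rests on the pentasubstituted benzene ring. Four contiguous ring carbons carry OCH3, H, the ketal O and the benzylic CH2, and the other two carry the C=O and the first CH2 of the 12-membered lactone. This pattern is what a 1,1-dimethoxy-3-silyloxy-1,3-diene leaves on a 2-ynoate.
2. The dihydropyran ring of the cis-fused furo[2,3-b]chromene ketal is opened at the aryl O–C(ketal) bond and the ketal CH3 is removed. This leads back to phenol 19, which bears a trans-α,β-disubstituted γ-butyrolactone, plus MeLi.
3. The benzene ring of 19 is cut at C(OMe)–C(CO2) and C(benzyl)–C(chain). This gives diene 10 and the (R)-ynolide 16, joined forward by Diels–Alder addition and loss of MeOH.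
4. Diene 10 comes from (S)-β-methyl-γ-butyrolactone by trans allylation, hydroboration–oxidation, acylation of ketene dimethyl acetal and silylation. Ynolide 16 comes from oct-1-yne and (S)-propylene oxide by alkyne zipper, carboxylation and inverting Mitsunobu closure.
5. Ring order: five-membered O-ring (bought as the lactone), then the 12-membered ynolide, then benzene, then the dihydropyran ketal ring.

Key step: step 11

Assumption: 1 and 12 are bought as single enantiomers. The (S)-epoxide is used because the ring closure in step 10 inverts the carbinol carbon to the required R configuration.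

**Fragment A: diene**

Step 1
Reactants: 1 (S)-4-methyldihydrofuran-2(3H)-one; 2 allyl bromide
Product: 3 (3S,4S)-3-allyl-4-methyldihydrofuran-2(3H)-one
Conditions: LiN(iPr)2 (1.05 equiv), THF, −78 °C; then 2, −78 → −40 °C
Reagents that add atoms: none
Why: Enolate alkylation (SN2 on an allylic bromide), in which the electrophile approaches the lithium enolate anti to the C4 methyl group and sets C3 as S (3,4-trans); an allyl halide is preferred to an acrylate acceptor because it reacts once and leaves no new enolate that could oligomerise or scramble C3.

Step 2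
Reactants: 3 (3S,4S)-3-allyl-4-methyldihydrofuran-2(3H)-one
Product: 5 (3S,4S)-3-(3-hydroxypropyl)-4-methyldihydrofuran-2(3H)-one, via B-alkyl-9-BBN adduct 4 (not isolated)
Conditions: 9-BBN (1.2 equiv), THF, 0 °C → rt; then H2O2, aq NaOAc, 0 °C → rt
Reagents that add atoms: 9-borabicyclo[3.3.1]nonane, [H]B1C2CCCC1CCC2 (boron unit, present in 4 only); hydrogen peroxide, OO (hydroxyl O of 5)
Why: Brown hydroboration–oxidation, in which 9-BBN adds anti-Markovnikov to the terminal alkene without touching the lactone and acetate-buffered peroxide replaces boron by OH while the lactone stays closed and both stereocentres stay untouched.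

Step 3
Reactants: 5 (3S,4S)-3-(3-hydroxypropyl)-4-methyldihydrofuran-2(3H)-one
Product: 6 3-[(3S,4S)-4-methyl-2-oxotetrahydrofuran-3-yl]propanoic acid
Conditions: TEMPO (cat.), PhI(OAc)2 (2.2 equiv), MeCN–H2O, rt
Reagents that add atoms: water, O (second oxygen of the acid)
Why: Nitroxyl-catalysed oxidation of a primary alcohol through the aldehyde hydrate to the acid, run close to neutral so that the lactone and its α-centre are not disturbed.

Step 4
Reactants: 6 3-[(3S,4S)-4-methyl-2-oxotetrahydrofuran-3-yl]propanoic acid
Product: 7 3-[(3S,4S)-4-methyl-2-oxotetrahydrofuran-3-yl]propanoyl chloride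
Conditions: (COCl)2 (1.3 equiv), DMF (cat.), CH2Cl2, 0 °C → rt; evaporate, use crude
Reagents that add atoms: oxalyl chloride, O=C(Cl)C(=O)Cl
Why: Acid chloride formation under Vilsmeier-type catalysis by DMF, which gives only gaseous by-products and leaves the lactone inert.

Step 5
Reactants: 7 3-[(3S,4S)-4-methyl-2-oxotetrahydrofuran-3-yl]propanoyl chloride; 8 1,1-dimethoxyethene (ketene dimethyl acetal)
Product: 9 (3S,4S)-3-(5,5-dimethoxy-3-oxopent-4-en-1-yl)-4-methyldihydrofuran-2(3H)-one
Conditions: 8 (2 equiv), Et3N (1.2 equiv), Et2O, 0 °C → rt, slow addition of 7; neutral work-up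
Reagents that add atoms: none
Why: C-acylation of an electron-rich ketene acetal by an acid chloride, after which Et3N deprotonates the dimethoxycarbenium ion before chloride can demethylate it and so delivers the push–pull β,β-dimethoxy enone.

Step 6
Reactants: 9 (3S,4S)-3-(5,5-dimethoxy-3-oxopent-4-en-1-yl)-4-methyldihydrofuran-2(3H)-one
Product: 10 (3S,4S)-3-[(2Z)-3-(tert-butyldimethylsilyloxy)-5,5-dimethoxypenta-2,4-dien-1-yl]-4-methyldihydrofuran-2(3H)-one
Conditions: TBSOTf (1.1 equiv), Et3N (2 equiv), Et2O, −78 → 0 °C; pentane extraction, filtration through basic alumina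
Reagents that add atoms: tert-butyldimethylsilyl triflate, CC(C)(C)[Si](C)(C)OS(=O)(=O)C(F)(F)F
Why: Soft enolisation–silylation, in which the strongly Lewis-basic vinylogous carbonate carbonyl is silylated ahead of the lactone and Et3N removes a proton from the only α′-CH2, which with this reagent pair should give the (Z)-silyl enol ether with the CH2 pointing outward from the diene.

**Fragment B: ynolide**

Step 7
Reactants: 11 oct-1-yne; 12 (S)-propylene oxide
Product: 13 (S)-undec-4-yn-2-ol
Conditions: n-BuLi (1.0 equiv), THF, −78 °C; DMPU, 12, −78 °C → rt; H2O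
Reagents that add atoms: none
Why: Epoxide alkynylation (SN2 opening by a lithium acetylide) at the unsubstituted carbon, so the stereocentre is not involved and stays S.

Step 8
Reactants: 13 (S)-undec-4-yn-2-ol
Product: 14 (S)-undec-10-yn-2-ol
Conditions: KH (4 equiv), H2N(CH2)3NH2, rt (gives KNH(CH2)3NH2); 13, 0 °C → rt; H2O
Reagents that add atoms: none
Why: Alkyne zipper isomerisation, in which the triple bond walks along the unbranched chain and is trapped as the terminal potassium acetylide, while the carbinol carbon sits as its alkoxide, cannot be crossed and is not epimerised.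

Step 9
Reactants: 14 (S)-undec-10-yn-2-ol
Product: 15 (S)-11-hydroxydodec-2-ynoic acid
Conditions: n-BuLi (2.2 equiv), THF, −78 → 0 °C; CO2 (g), −78 °C → rt; aq HCl
Reagents that add atoms: carbon dioxide, O=C=O
Why: Carboxylation of the lithium acetylide within the alkoxide/acetylide dianion, where any alkyl carbonate formed at oxygen falls apart again on acidification.

Step 10
Reactants: 15 (S)-11-hydroxydodec-2-ynoic acid
Product: 16 (R)-12-methyloxacyclododec-3-yn-2-one
Conditions: PPh3 (3 equiv), DIAD (3 equiv), toluene, 0 °C (betaine preformed); syringe-pump addition of 15, 0 °C → rt, final 2 mM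
Reagents that add atoms: none
Why: Mitsunobu macrolactonisation (12-exo-tet), in which the alcohol rather than the acid is activated, so no electrophilic acyl-ynoate prone to conjugate addition or allene formation arises, and the acidic ynoate carboxylate displaces the oxyphosphonium group by SN2 with inversion (S to R).

**Union and endgame**

Step 11
Reactants: 10 (3S,4S)-3-[(2Z)-3-(tert-butyldimethylsilyloxy)-5,5-dimethoxypenta-2,4-dien-1-yl]-4-methyldihydrofuran-2(3H)-one; 16 (R)-12-methyloxacyclododec-3-yn-2-one
Product: 19 phenolic (R)-12-membered benzolactone bearing the (3S,4S)-lactonylmethyl group, via cyclohexa-1,4-diene cycloadduct 17 (not isolated), via aryl silyl ether 18 (not isolated)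
Conditions: 10 (2 equiv), toluene (concentrated), sealed tube, 150 °C; cool; Bu4NF, AcOH, THF, 0 °C → rt
Reagents that add atoms: none
Why: A thermal, strongly asynchronous [4+2] cycloaddition joins the CH terminus of 10 (made nucleophilic by the silyloxy group and, vinylogously, by both methoxy groups) to the β-carbon of ynoate 16 and the ketene acetal carbon to the α-carbon, giving the 1,4-cyclohexadiene 17. In 17 a dimethyl ketal carbon lies across the ring from a doubly allylic C–H, so methanol should be lost by 1,4-elimination at the reaction temperature to give arene 18, and buffered fluoride then frees phenol 19 and carries any remaining 17 to the same product. The closest known reaction types are the Diels–Alder/aromatisation of 1,1-dialkoxy-3-silyloxybutadienes with β-alkyl 2-alkynoates and of bis-silyloxy dienes with macrocyclic ynolides. The only ring closed is the benzene ring, built by intermolecular [4+2] annulation across the triple bond of the preformed 12-membered lactone and therefore ortho-fused to it. The single new sp3 carbon of 17 is erased on aromatisation, and the three existing stereocentres lie away from the reacting atoms and meet no base. The selectivity needed is regiochemical and is secured by the matched polarisation of diene and ynoate; the (Z)-enol ether keeps the side chain outside the s-cis diene, and the second equivalent of 10 covers the portion consumed by the released methanol.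

Step 12
Reactants: 19 phenolic (R)-12-membered benzolactone bearing the (3S,4S)-lactonylmethyl group
Product: 20 methyl lactol of 19 (2-hydroxy-2,4-dimethyltetrahydrofuran-3-ylmethyl arene; anomers in equilibrium)
Conditions: MeLi (2.2 equiv), THF, −78 °C; AcOH, −78 °C
Reagents that add atoms: methyllithium, [Li]C
Why: 1,2-Addition of an organolithium to a γ-lactone, in which the first equivalent forms the phenoxide and the second adds to the open butyrolactone carbonyl to give a lithium hemiketal alkoxide that should persist at −78 °C until the quench, while the di-ortho-substituted secondary benzoate of the macrocycle is shielded; the hemiketal centre is re-formed in step 13 and needs no control here.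

Step 13
Reactants: 20 methyl lactol of 19
Product: 21 lasiodiplactone A
Conditions: CSA (cat.), 4 Å MS, CH2Cl2, rt
Reagents that add atoms: none
Why: Acid-catalysed intramolecular ketalisation under thermodynamic control, in which the lactol ionises to the methyl oxocarbenium ion and the neighbouring phenol closes the dihydropyran ring (6-exo-trig) from the face of the benzylic CH2, because only the cis-fused furo[2,3-b]chromene is unstrained; this sets the ketal carbon as S, and the C-methyl group on the convex face (trans to the benzylic CH2) is also the stable arrangement should the α-carbon equilibrate.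

**Compound list**
1 | (S)-4-methyldihydrofuran-2(3H)-one | O=C1C[C@H](C)CO1 | starting material
2 | allyl bromide | C=CCBr | starting material
3 | (3S,4S)-3-allyl-4-methyldihydrofuran-2(3H)-one | C=CC[C@H]1[C@H](C)COC1=O | intermediate
4 | 9-[3-((3S,4S)-4-methyl-2-oxotetrahydrofuran-3-yl)propyl]-9-borabicyclo[3.3.1]nonane | C1CCC2CCCC1B2CCC[C@H]1[C@H](C)COC1=O | intermediate
5 | (3S,4S)-3-(3-hydroxypropyl)-4-methyldihydrofuran-2(3H)-one | OCCC[C@H]1[C@H](C)COC1=O | intermediate
6 | 3-[(3S,4S)-4-methyl-2-oxotetrahydrofuran-3-yl]propanoic acid | OC(=O)CC[C@H]1[C@H](C)COC1=O | intermediate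
7 | 3-[(3S,4S)-4-methyl-2-oxotetrahydrofuran-3-yl]propanoyl chloride | ClC(=O)CC[C@H]1[C@H](C)COC1=O | intermediate
8 | 1,1-dimethoxyethene | COC(=C)OC | starting material
9 | (3S,4S)-3-(5,5-dimethoxy-3-oxopent-4-en-1-yl)-4-methyldihydrofuran-2(3H)-one | COC(OC)=CC(=O)CC[C@H]1[C@H](C)COC1=O | intermediate
10 | (3S,4S)-3-[(2Z)-3-(tert-butyldimethylsilyloxy)-5,5-dimethoxypenta-2,4-dien-1-yl]-4-methyldihydrofuran-2(3H)-one | COC(OC)=C/C(O[Si](C)(C)C(C)(C)C)=C/C[C@H]1[C@H](C)COC1=O | intermediate
11 | oct-1-yne | C#CCCCCCC | starting material
12 | (S)-propylene oxide | C[C@H]1CO1 | starting material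
13 | (S)-undec-4-yn-2-ol | C[C@H](O)CC#CCCCCCC | intermediate
14 | (S)-undec-10-yn-2-ol | C[C@H](O)CCCCCCCC#C | intermediate
15 | (S)-11-hydroxydodec-2-ynoic acid | C[C@H](O)CCCCCCCC#CC(=O)O | intermediate
16 | (R)-12-methyloxacyclododec-3-yn-2-one | C[C@@H]1CCCCCCCC#CC(=O)O1 | intermediate
17 | cyclohexa-1,4-diene cycloadduct (ring carbons in order: C(OMe)2, CH=, =C(OTBS), CH(CH2-lactone) of undefined configuration, =C(chain), =C(C=O)), fused to the (R)-12-membered lactone | COC1(OC)C=C(O[Si](C)(C)C(C)(C)C)C(C[C@H]3[C@H](C)COC3=O)C2=C1C(=O)O[C@H](C)CCCCCCC2 | intermediate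
18 | tert-butyldimethylsilyl ether of 19 | COc1cc(O[Si](C)(C)C(C)(C)C)c(C[C@H]2[C@H](C)COC2=O)c2c1C(=O)O[C@H](C)CCCCCCC2 | intermediate
19 | benzolactone whose benzene ring carries in sequence the macrolactone C=O, OMe, H, OH, CH2-[(3S,4S)-4-methyl-2-oxotetrahydrofuran-3-yl] and the first CH2 of the (CH2)7 chain; carbinol carbon R | COc1cc(O)c(C[C@H]2[C@H](C)COC2=O)c2c1C(=O)O[C@H](C)CCCCCCC2 | intermediate
20 | methyl lactol of 19 (butyrolactone C=O replaced by C(CH3)(OH); anomeric carbon undefined) | COc1cc(O)c(C[C@H]2[C@H](C)COC2(C)O)c2c1C(=O)O[C@H](C)CCCCCCC2 | intermediate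
21 | lasiodiplactone A (carbinol R; ring-fusion CH S; CH(CH3) S; ketal carbon S) | COc1cc2c(c3c1C(=O)O[C@H](C)CCCCCCC3)C[C@H]1[C@H](C)CO[C@@]1(C)O2 | target

**Step count:** 13 steps in total. The longest linear sequence is 9 steps (steps 1–6, then 11–13).

**Steps most likely to fail**

1. Step 11.
 - Risk: bond formation between two substituted termini may be so slow that thermal decay and methanolysis of the diene outrun the cycloaddition.
 - Fallback: reverse the order of ring formation, building the arene first on an open-chain ynoate and closing the macrolactone second. The fallback sets out from 14 and 10 and returns at 19.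
 - 14 is silylated (TBSCl, imidazole, DMF) to (S)-tert-butyldimethyl(undec-10-yn-2-yloxy)silane F1.
 - The lithium acetylide of F1 (n-BuLi, THF, −78 °C) is acylated with 2-(trimethylsilyl)ethyl chloroformate to 2-(trimethylsilyl)ethyl (S)-11-(tert-butyldimethylsilyloxy)dodec-2-ynoate F2.
 - F2 belongs to the standard dienophile class for such dienes and can be used in large excess, so 10 becomes the limiting partner. Heating the two should give the open-chain cyclohexadiene adduct F3, which loses methanol to the pentasubstituted benzoate F4.
 - Excess Bu4NF removes both silyl ethers and fragments the silylethyl ester without attack at the hindered carbonyl, giving the seco acid F5.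
 - Mitsunobu macrolactonisation (PPh3, DIAD, toluene, high dilution) activates the alcohol, so the hindrance of the acid does not matter, and inverts S to R to give 19.

2. Step 12.
 - Risk: the tetrahedral intermediate may collapse before the quench and take up a second methyl group, the lactone may be enolised instead of attacked, or the lithium phenoxide may be poorly soluble at low temperature.
 - Fallback: carbonyl methylenation followed by acid-induced addition of the phenol. The fallback sets out from 18, isolated by leaving out the fluoride treatment in step 11, and returns at 21.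
 - Petasis methylenation (Cp2TiMe2, toluene, 70 °C) should convert the unhindered butyrolactone carbonyl into the 2-methylenetetrahydrofuran (exocyclic enol ether) F6 and spare the shielded benzoate.
 - HF·pyridine in THF then cleaves the aryl silyl ether and protonates the enol ether at its CH2 terminus. This creates the ketal methyl group and the same oxocarbenium ion as in step 13, which the phenol captures to give 21.

3. Step 10.
 - Risk: intermolecular esterification to diolide and oligomers, elimination of the activated secondary alcohol, and phosphine addition to the ynoate may all compete with ring closure.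
 - Fallback: close the ring at the triple bond by ring-closing alkyne metathesis. The fallback sets out from 14 and returns at 16.
 - The dianion of 14 (n-BuLi, 2.1 equiv, THF–DMPU) is C-methylated with MeI to (S)-dodec-10-yn-2-ol F7.
 - Intermolecular Mitsunobu esterification with but-2-ynoic acid (PPh3, DIAD, THF) proceeds with inversion and gives (R)-dodec-10-yn-2-yl but-2-ynoate F8.
 - Mo(≡CC6H4OMe)(OSiPh3)3 (cat.) with 5 Å MS in dilute toluene should close the 12-membered ring to 16 with expulsion of but-2-yne.

**Further compounds**
F1 | step 11 | (S)-tert-butyldimethyl(undec-10-yn-2-yloxy)silane | C[C@H](O[Si](C)(C)C(C)(C)C)CCCCCCCC#C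
F2 | step 11 | 2-(trimethylsilyl)ethyl (S)-11-(tert-butyldimethylsilyloxy)dodec-2-ynoate | C[C@H](O[Si](C)(C)C(C)(C)C)CCCCCCCC#CC(=O)OCC[Si](C)(C)C
F3 | step 11 | open-chain cyclohexa-1,4-diene adduct of 10 and F2 | COC1(OC)C=C(O[Si](C)(C)C(C)(C)C)C(C[C@H]2[C@H](C)COC2=O)C(CCCCCCC[C@H](C)O[Si](C)(C)C(C)(C)C)=C1C(=O)OCC[Si](C)(C)C
F4 | step 11 | 2-(trimethylsilyl)ethyl benzoate carrying OMe, H, OTBS, the (3S,4S)-lactonylmethyl group and the (S)-8-(tert-butyldimethylsilyloxy)nonyl chain | COc1cc(O[Si](C)(C)C(C)(C)C)c(C[C@H]2[C@H](C)COC2=O)c(CCCCCCC[C@H](C)O[Si](C)(C)C(C)(C)C)c1C(=O)OCC[Si](C)(C)C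
F5 | step 11 | seco acid (free phenol, (S)-8-hydroxynonyl chain, free benzoic acid) | COc1cc(O)c(C[C@H]2[C@H](C)COC2=O)c(CCCCCCC[C@H](C)O)c1C(=O)O
F6 | step 12 | exocyclic enol ether of 18 (butyrolactone C=O replaced by C=CH2) | COc1cc(O[Si](C)(C)C(C)(C)C)c(C[C@H]2[C@H](C)COC2=C)c2c1C(=O)O[C@H](C)CCCCCCC2
F7 | step 10 | (S)-dodec-10-yn-2-ol | C[C@H](O)CCCCCCCC#CC
F8 | step 10 | (R)-dodec-10-yn-2-yl but-2-ynoate | CC#CC(=O)O[C@H](C)CCCCCCCC#CC
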